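Numbering used throughout: ring A is the hydroquinone ring (C1 carries the ether oxygen, C2 and C5 the hydroxyls, C4 and C6 bromine, C3 hydrogen). Ring B is the outer ring (C1' ether oxygen, C2', C3' and C5' bromine, C4' hydroxyl, C6' hydrogen). The target is achiral.

## The problem

Compound 9 is two benzene rings joined only through one ether oxygen (C1–O–C1'). It has no stereocenter and no ring to close, so the task is purely one of regiochemistry on a diaryl ether. Five C–Br bonds (C4, C6, C2', C3', C5') and three hydroxyls (C2, C5, C4') must be placed while C3 and C6' remain C–H. C3 is the awkward position: it lies ortho to the C2 hydroxyl yet must not be halogenated, so the C2 oxygen has to be distinguished from the C5 oxygen whenever electrophilic bromine is present. Ring A is a bromohydroquinone and is oxidised to a quinone by bromine, by peroxide and by air in alkali. The C2 oxygen and the C2' bromine are also placed so that hot base or light could close a dibenzo-p-dioxin, and five aryl bromides exclude organolithium reagents and catalytic hydrogenation late in the route. The exploitable feature is that C5–OH and C4'–OH are each flanked by two bromines (C4/C6 and C3'/C5') and each has an oxygen-bearing carbon para to it (C2 and C1'). That is the pattern left by exhaustive ortho-bromination of a para-blocked phenol. Four of the five bromines can therefore be placed by the directing power of two free phenols; only C2'–Br, ortho to the ether oxygen and meta to its hydroxyl, falls outside that logic.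

## Retrosynthesis

**9 ⇒ 8 (S–O bond).** The C2 hydroxyl is traced back to a methanesulfonate, 8. During bromination a free C2–OH would make ring A a hydroquinone, which Br2 oxidises, and would direct bromine to C3. A sulfonate is electron-withdrawing, survives Br2/HBr and BBr3, and is removed by hydroxide. The forward step must only cleave S–O without oxidising the liberated bromohydroquinone.

**8 ⇒ 7 (four C–Br bonds: C4, C6, C3', C5').** All four bromines ortho to the two free phenols are removed in one disconnection, leading to diphenol 7. The neighbouring choice, bringing these bromines in on pre-halogenated building blocks, would require two non-commercial polybromo arenes, each with its own regiochemical problem. The C2' bromine is treated differently. Adding it last with a Lewis acid would have to distinguish C2' from C6' after the first substitution, on a substrate with two 2,6-dibromophenols prone to ipso attack. It is therefore carried from the start as a spectator in a commercial bromophenol. Compound 7 holds one bromine instead of five, and the forward reaction is asked only to follow the ortho preference of phenols.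

**7 ⇒ 6 (two O–CH3 bonds).** The two free phenols are masked as methyl ethers in 6. Methyl ethers are what the commercial building blocks carry, they survive every earlier step, and BBr3 removes both without touching the mesylate or the diaryl ether.

**6 ⇒ 5 (S–O bond).** The mesylate comes from phenol 5. At this stage the C2 oxygen is the only free hydroxyl in the molecule, so the C2/C5 differentiation needs no selectivity.

**5 ⇒ 3 via 4 (C2–O from C2–CHO).** The C2 oxygen is traced to a formyl group through aryl formate 4 (Baeyer–Villiger/Dakin logic). The aldehyde serves twice: it activates the neighbouring carbon for ether formation and then becomes the oxygen that will carry the mesylate. The ortho aryloxy and para methoxy groups make the aryl group of 3 a good migrating group.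

**3 ⇒ 1 + 2 (C1–O bond).** The diaryl ether is cut next to the formyl-activated carbon, giving 2-bromo-4-methoxyphenol 1 and 2-fluoro-4-methoxybenzaldehyde 2, both commercial. Addition–elimination needs no metal, so the C2' bromine of 1 is untouched. The alternative cut at C1'–O would need an activated ring B electrophile that does not exist in this substitution pattern.

## Roads not taken

**Alternative 1: ring B by chromium carbene benzannulation.**
- **Cut and key step.** Ring B is dissected at C1'–C6', C3'–C4' and C4'–C5'. The carbene complex A2, made from the fully substituted ring A phenol A1, would be heated with a silylacetylene. Alkyne insertion, insertion of one carbonyl ligand and electrocyclisation would give the 4-aryloxyphenol A3, whose two C–Si bonds mark C2' and C5' for later ipso-bromodesilylation.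
- **Merits.** The C2' bromine is placed by construction, not by a purchased bromophenol, and ring A never meets Br2 as a free phenol. In regiochemical certainty at C2' and in protection of ring A this road is the better one.
- **Weak points.** Aryloxycarbene complexes are labile because the aryloxide leaves easily from the carbene carbon. Chromium is stoichiometric. A1 needs its own regiocontrolled synthesis. After the key step there remain two bromodesilylations (with protodesilylation by HBr competing next to a hydroxyl), one phenol-directed bromination at C3' and two demethylations.
- **Comparison.** It builds an ordinary para-oxygenated benzene ring that can be bought. The chosen plan obtains the C2' bromine by purchase in 1, protects ring A with one mesylation, and is complete in six steps.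

**Alternative 2: aryne aryloxy-bromination.**
- **Cut and key step.** The C1'–O and C2'–Br bonds are cut across an aryne. Fluoride would release benzyne A5 from silylaryl triflate A4. The phenoxide of A1 would add at C1', the carbon remote from the C3' bromine, and the C2' aryl anion would be trapped by a positive-bromine donor to give trimethyl ether A6. Three demethylations would finish.
- **Merits.** It is the most convergent of the four plans, and it forms the ether and the one bromine that phenol direction cannot place in a single step. On convergence it is superior in principle.
- **Weak points.** The C2' anion sits ortho to the C3' bromine and can expel bromide to form a second aryne, or be protonated, before the bromine donor arrives. The phenoxide can itself consume the bromine donor. A4 requires silyl and triflate groups on a ring already holding two bromines, which conflicts with the metalation chemistry normally used to make such precursors. Both partners need long syntheses.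
- **Comparison.** The chosen plan has no intermediate of uncertain fate, and its six linear steps are fewer than the steps needed to prepare A1 and A4 alone.

**Alternative 3: ring A from a squarate-derived vinylcyclobutenone.**
- **Cut and key step.** The C4–C5 bond of ring A is cut. Heating racemic cyclobutenone A7 would open the four-membered ring to a dienylketene (methoxy rotating outward, vinyl inward). A 6π electrocyclisation would form C4–C5, and tautomerisation would give phenol A8 with C6–Br, the ether and a methylated C2 oxygen in place. One ortho bromination at C4 and two demethylations would follow.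
- **Merits.** The contiguous C5/C6/C1/C2 array is fixed by construction, the two ring A oxygens emerge already differentiated, C3 is never at risk, and the stereocenter of A7 vanishes on aromatisation. In differentiating the ring A oxygens this road is better than a protecting-group solution.
- **Weak points.** A7 must be assembled from a squarate ester in several steps. These include addition–elimination with the fully brominated ring B phenol A9, which is not commercial; a vinylmetal addition in the presence of aryl bromides; and introduction of a reactive vinylic bromine. The last ring A bromine still enters by phenol-directed bromination, so the chemistry of the chosen plan is reduced, not avoided.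
- **Comparison.** The chosen plan achieves the same oxygen differentiation with one mesylation and is far shorter.

Key step: step 5

## Route

Step 1
Reactants: 1 2-bromo-4-methoxyphenol; 2 2-fluoro-4-methoxybenzaldehyde
Product: 3 2-(2-bromo-4-methoxyphenoxy)-4-methoxybenzaldehyde
Conditions: K2CO3, DMAc, 120 °C
Reagents that add atoms: none
Why: Nucleophilic aromatic substitution (SNAr): the ortho formyl group stabilises the Meisenheimer adduct and fluoride leaves readily, while the C–Br bond of 1 is inert without a transition metal. DMAc replaces DMF so that no dimethylamine competes for the fluorine-bearing carbon.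

Step 2
Reactants: 3 2-(2-bromo-4-methoxyphenoxy)-4-methoxybenzaldehyde
Product: 5 2-(2-bromo-4-methoxyphenoxy)-4-methoxyphenol, via aryl formate 4 (not isolated)
Conditions: mCPBA, CH2Cl2, 0 °C to rt; aq. NaHCO3 wash; then Et3N, MeOH, rt
Reagents that add atoms: mCPBA, O=C(OO)c1cccc(Cl)c1
Why: Baeyer–Villiger (Dakin-type) oxidation: in the Criegee adduct the aryl group, made electron-rich by its ortho aryloxy and para methoxy groups, migrates in preference to hydride to give formate 4, which base-catalysed methanolysis cleaves. The phenol is released only after the peracid has been washed out, so it is not exposed to the oxidant.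

Step 3
Reactants: 5 2-(2-bromo-4-methoxyphenoxy)-4-methoxyphenol
Product: 6 2-(2-bromo-4-methoxyphenoxy)-4-methoxyphenyl methanesulfonate
Conditions: MsCl, Et3N, CH2Cl2, 0 °C
Reagents that add atoms: methanesulfonyl chloride, CS(=O)(=O)Cl
Why: O-Sulfonylation of the only free phenol is fast at 0 °C even beside the ortho aryloxy group. The mesylate is chosen because it resists BBr3 and Br2/HBr and withdraws electron density from ring A.

Step 4
Reactants: 6 2-(2-bromo-4-methoxyphenoxy)-4-methoxyphenyl methanesulfonate
Product: 7 2-(2-bromo-4-hydroxyphenoxy)-4-hydroxyphenyl methanesulfonate
Conditions: BBr3, CH2Cl2, −78 °C to rt; then H2O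
Reagents that add atoms: none
Why: Lewis acid cleavage of aryl methyl ethers: BBr3 coordinates each methoxy oxygen and bromide removes the methyl group by SN2. The diaryl ether offers no sp3 carbon and aryl sulfonates are inert to BBr3; water hydrolyses the aryl borates to the two phenols.

Step 5
Reactants: 7 2-(2-bromo-4-hydroxyphenoxy)-4-hydroxyphenyl methanesulfonate
Product: 8 3,5-dibromo-4-hydroxy-2-(2,3,5-tribromo-4-hydroxyphenoxy)phenyl methanesulfonate
Conditions: Br2 (4.2 equiv), glacial AcOH, rt, dark; then aq. Na2S2O3
Reagents that add atoms: bromine, BrBr
Why: Electrophilic aromatic substitution, four times over: each free hydroxyl donates into its ring, bromine attacks an ortho carbon to give an arenium ion, and loss of a proton restores the arene. The closest known reaction type is the exhaustive ortho,ortho-dibromination of para-substituted phenols, in particular 4-aryloxyphenols, with Br2 in acetic acid. On ring A the C5 hydroxyl directs to C4 (also para to the ether oxygen) and C6 (also ortho to it); on ring B the C4' hydroxyl directs to C5' and to C3', which lies next to the resident C2' bromine and should fill last. The selectivity needed is substitution only ortho to the two free hydroxyls: C3 is meta to both oxygen donors of ring A and ortho to the electron-withdrawing sulfonate, C6' is meta to its hydroxyl, and both para positions carry oxygen, so the reaction should stop after four equivalents. The mesylate also prevents ring A from being a free hydroquinone, which bromine would oxidise to a quinone. Glacial solvent is specified because ipso attack at C1' or C2 reverses in the absence of water but would lead to quinones if the bromodienone were hydrolysed. No ring is closed and no stereocenter is formed.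

Step 6
Reactants: 8 3,5-dibromo-4-hydroxy-2-(2,3,5-tribromo-4-hydroxyphenoxy)phenyl methanesulfonate
Product: 9 3,5-dibromo-2-(2,3,5-tribromo-4-hydroxyphenoxy)benzene-1,4-diol
Conditions: NaOH (2 M aq.), MeOH, 60 °C, degassed, argon; then aq. HCl, Na2S2O4
Reagents that add atoms: none
Why: Alkaline hydrolysis of an aryl sulfonate by attack of hydroxide at sulfur with S–O cleavage; aryl bromides and the diaryl ether do not react with hydroxide at this temperature. Oxygen is excluded and Na2S2O4 is present on acidification because the product is a bromohydroquinone that air oxidises in base.

## Compound list

1 | 2-bromo-4-methoxyphenol | COc1ccc(O)c(Br)c1 | starting material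
2 | 2-fluoro-4-methoxybenzaldehyde | COc1ccc(C=O)c(F)c1 | starting material
3 | 2-(2-bromo-4-methoxyphenoxy)-4-methoxybenzaldehyde | COc1ccc(C=O)c(Oc2ccc(OC)cc2Br)c1 | intermediate
4 | 2-(2-bromo-4-methoxyphenoxy)-4-methoxyphenyl formate (aryl formate, not isolated) | COc1ccc(OC=O)c(Oc2ccc(OC)cc2Br)c1 | intermediate
5 | 2-(2-bromo-4-methoxyphenoxy)-4-methoxyphenol | COc1ccc(O)c(Oc2ccc(OC)cc2Br)c1 | intermediate
6 | 2-(2-bromo-4-methoxyphenoxy)-4-methoxyphenyl methanesulfonate | COc1ccc(OS(C)(=O)=O)c(Oc2ccc(OC)cc2Br)c1 | intermediate
7 | 2-(2-bromo-4-hydroxyphenoxy)-4-hydroxyphenyl methanesulfonate | CS(=O)(=O)Oc1ccc(O)cc1Oc1ccc(O)cc1Br | intermediate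
8 | 3,5-dibromo-4-hydroxy-2-(2,3,5-tribromo-4-hydroxyphenoxy)phenyl methanesulfonate | CS(=O)(=O)Oc1cc(Br)c(O)c(Br)c1Oc1cc(Br)c(O)c(Br)c1Br | intermediate
9 | 3,5-dibromo-2-(2,3,5-tribromo-4-hydroxyphenoxy)benzene-1,4-diol (CNP0084224.0) | Oc1cc(Br)c(O)c(Br)c1Oc1cc(Br)c(O)c(Br)c1Br | target

## Step count and least certain steps

Total step count: 6. Longest linear sequence: 6 steps (1 and 2 both enter in step 1).

**Step 5 (key step).**
- **Risk.** Oxidation in place of substitution is the most likely failure. Ipso attack of bromine at an oxygen-bearing carbon para to a free hydroxyl (C2 or C1'), followed by capture of the bromodienone by traces of water, would collapse to a quinone with loss of the methanesulfonyl group on ring A or scission of the ether at ring B. A lesser risk is stalling before the crowded C3' is filled, leaving a mixture of bromination levels.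
- **Fallback.** It sets out from 3 and returns at 9, keeping the fourfold bromination but holding the C2 oxygen as a formyl carbon. Aldehyde 3 is demethylated with BBr3 in CH2Cl2 to 2-(2-bromo-4-hydroxyphenoxy)-4-hydroxybenzaldehyde F1. F1 is brominated with four equivalents of Br2 in acetic acid to 3,5-dibromo-4-hydroxy-2-(2,3,5-tribromo-4-hydroxyphenoxy)benzaldehyde F2. A Dakin oxidation of this para-hydroxybenzaldehyde (H2O2, aqueous NaOH, argon, rt) then turns the formyl group into the C2 hydroxyl and gives 9.
- **Why it helps and what it costs.** Ring A then has carbon para to its hydroxyl during bromination and cannot collapse to a quinone by loss of a sulfonyl group. The sequence is two steps shorter. It is held in reserve because its last step exposes the bromohydroquinone to alkaline peroxide, and because ring B behaves exactly as in the main route.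

**Step 6.**
- **Risk.** S–O cleavage may be slow because both bromophenols are ionised in alkali and the departing aryloxide would be a dianion. Forcing conditions would invite air oxidation of the hydroquinone dianion and intramolecular displacement of the C2' bromide by the freed C2 phenoxide, closing a dibenzo-p-dioxin.
- **Fallback.** It sets out from 5 and returns at 9, using a sulfonate that is removed by thiolate attack on its own nitroarene ring instead of by hydroxide. Phenol 5 is converted with 2,4-dinitrobenzenesulfonyl chloride and Et3N into 2-(2-bromo-4-methoxyphenoxy)-4-methoxyphenyl 2,4-dinitrobenzenesulfonate F3. BBr3 gives 2-(2-bromo-4-hydroxyphenoxy)-4-hydroxyphenyl 2,4-dinitrobenzenesulfonate F4. Br2 in acetic acid gives 3,5-dibromo-4-hydroxy-2-(2,3,5-tribromo-4-hydroxyphenoxy)phenyl 2,4-dinitrobenzenesulfonate F5. Thiophenol with K2CO3 in DMF at rt then adds to the dinitroarene at the sulfur-bearing carbon and releases 9 under mild, reducing conditions.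

**Step 1.**
- **Risk.** Addition may be sluggish because the para methoxy group feeds electron density into the formyl group and weakens its activation of the C–F carbon, and the ortho-bromophenoxide is hindered and weakly nucleophilic. Prolonged heating would then erode the aldehyde by base-induced disproportionation.
- **Fallback.** It sets out from 1 and returns at 3, replacing addition–elimination by copper-catalysed C–O coupling. Phenol 1 is coupled with commercial 2-bromo-4-methoxybenzaldehyde F6 under Ullmann conditions (CuI, N,N-dimethylglycine, Cs2CO3, dioxane, 90 °C). The formyl-activated C–Br bond of the aldehyde partner should react in preference to the electron-rich C–Br bond of 1.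

## Further compounds

F1 | step 5 | 2-(2-bromo-4-hydroxyphenoxy)-4-hydroxybenzaldehyde | O=Cc1ccc(O)cc1Oc1ccc(O)cc1Br
F2 | step 5 | 3,5-dibromo-4-hydroxy-2-(2,3,5-tribromo-4-hydroxyphenoxy)benzaldehyde | O=Cc1cc(Br)c(O)c(Br)c1Oc1cc(Br)c(O)c(Br)c1Br
F3 | step 6 | 2-(2-bromo-4-methoxyphenoxy)-4-methoxyphenyl 2,4-dinitrobenzenesulfonate | COc1ccc(OS(=O)(=O)c2ccc([N+](=O)[O-])cc2[N+](=O)[O-])c(Oc2ccc(OC)cc2Br)c1
F4 | step 6 | 2-(2-bromo-4-hydroxyphenoxy)-4-hydroxyphenyl 2,4-dinitrobenzenesulfonate | Oc1ccc(OS(=O)(=O)c2ccc([N+](=O)[O-])cc2[N+](=O)[O-])c(Oc2ccc(O)cc2Br)c1
F5 | step 6 | 3,5-dibromo-4-hydroxy-2-(2,3,5-tribromo-4-hydroxyphenoxy)phenyl 2,4-dinitrobenzenesulfonate | Oc1c(Br)cc(OS(=O)(=O)c2ccc([N+](=O)[O-])cc2[N+](=O)[O-])c(Oc2cc(Br)c(O)c(Br)c2Br)c1Br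
F6 | step 1 | 2-bromo-4-methoxybenzaldehyde (commercial coupling partner) | COc1ccc(C=O)c(Br)c1
A1 | alternative 1 | 2,4-dibromo-3,6-dimethoxyphenol | COc1cc(Br)c(OC)c(Br)c1O
A2 | alternative 1 | pentacarbonyl[(2,4-dibromo-3,6-dimethoxyphenoxy)(1-trimethylsilylvinyl)carbene]chromium | C=C([Si](C)(C)C)C(Oc1c(OC)cc(Br)c(OC)c1Br)=[Cr](=C=O)(=C=O)(=C=O)(=C=O)=C=O
A3 | alternative 1 | 4-(2,4-dibromo-3,6-dimethoxyphenoxy)-2,5-bis(trimethylsilyl)phenol | COc1cc(Br)c(OC)c(Br)c1Oc1cc([Si](C)(C)C)c(O)cc1[Si](C)(C)C
A4 | alternative 2 | 3,5-dibromo-4-methoxy-2-(trimethylsilyl)phenyl trifluoromethanesulfonate | COc1c(Br)cc(OS(=O)(=O)C(F)(F)F)c([Si](C)(C)C)c1Br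
A5 | alternative 2 | 3,5-dibromo-4-methoxybenzyne | COC1=C(Br)C#CC=C1Br
A6 | alternative 2 | 1,3-dibromo-2,5-dimethoxy-4-(2,3,5-tribromo-4-methoxyphenoxy)benzene | COc1c(Br)cc(Oc2c(OC)cc(Br)c(OC)c2Br)c(Br)c1Br
A7 | alternative 3 | racemic 2-bromo-4-methoxy-3-(2,3,5-tribromo-4-methoxyphenoxy)-4-vinylcyclobut-2-en-1-one | COC1(C=C)C(Oc2cc(Br)c(OC)c(Br)c2Br)=C(Br)C1=O
A8 | alternative 3 | 2-bromo-4-methoxy-3-(2,3,5-tribromo-4-methoxyphenoxy)phenol | COc1ccc(O)c(Br)c1Oc1cc(Br)c(OC)c(Br)c1Br
A9 | alternative 3 | 2,3,5-tribromo-4-methoxyphenol | COc1c(Br)cc(O)c(Br)c1Br
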